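## Retrosynthetic overview

1. The target comes from an N-Boc/O-TBS decahydroquinolin-3-ol and (E)-oct-2-enoic acid (hexanal + malonic acid). Acylation comes late and one acidic deprotection finishes the synthesis.
2. The cis-decahydroquinolin-3-ol comes from a 3-oxo-tetrahydroquinoline dienone by 1,2-reduction (sets C3) and then OH-directed hydrogenation (sets C4a and C8a).
3. The dienone comes from a 2-(1-aminoethyl)-4-alkyl-4,5,6,7-tetrahydrobenzofuran by oxidative furan-to-dihydropyridinone ring expansion (aza-Achmatowicz, forms N1–C8a) and dehydration.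
4. The furan comes from a 2-alkynylcyclohexenone and the side-chain alkene by an asymmetric alkylative furan annulation (C5–C1' bond, C5 stereocentre, furan ring). The ynenone comes from 2-iodocyclohexenone and (R)-N-Boc-but-3-yn-2-amine. The alkene comes from (R)-propyloxirane and allyl Grignard.
5. Ring order: carbocycle (bought), then furan, then piperidine by expansion of the furan.

Assumption: (R)-2-propyloxirane, 2-iodocyclohex-2-en-1-one and tert-butyl (R)-but-3-yn-2-ylcarbamate are taken as catalogue compounds. The sense of induction of the phosphoramidite in step 3 is assigned by analogy with dialkylzinc additions to cyclohexenone, and the antipodal ligand is equally available.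

## Route

Step 1
Reactants: 1 (R)-2-propyloxirane; 2 allylmagnesium bromide
Product: 4 (R)-tert-butyldimethyl(oct-7-en-4-yloxy)silane, via bromomagnesium alkoxide 3 (not isolated)
Conditions: CuI (10 mol %), Et2O, −30 → 0 °C; then TBSOTf, 0 °C → rt
Reagents that add atoms: tert-butyldimethylsilyl triflate (TBSOTf), CC(C)(C)[Si](C)(C)OS(=O)(=O)C(F)(F)F
Why: Cu-catalysed SN2 epoxide opening at the unsubstituted carbon leaves the carbinol centre (future C5', R) untouched, and the magnesium alkoxide is O-silylated in the same flask.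

Step 2
Reactants: 5 2-iodocyclohex-2-en-1-one; 6 tert-butyl (R)-but-3-yn-2-ylcarbamate
Product: 7 tert-butyl N-[(2R)-4-(6-oxocyclohex-1-en-1-yl)but-3-yn-2-yl]carbamate
Conditions: PdCl2(PPh3)2 (3 mol %), CuI (6 mol %), i-Pr2NH, THF, 0 °C → rt
Reagents that add atoms: none
Why: Sonogashira coupling of an α-iodoenone with a terminal alkyne is a standard entry to 2-(1-alkynyl)-2-alken-1-ones, and the propargylic centre (future C2, R) is not involved.

Step 3
Reactants: 4 (R)-tert-butyldimethyl(oct-7-en-4-yloxy)silane; 7 tert-butyl N-[(2R)-4-(6-oxocyclohex-1-en-1-yl)but-3-yn-2-yl]carbamate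
Product: 10 tert-butyl N-[(1R)-1-{(4S)-4-[(5R)-5-(tert-butyldimethylsilyloxy)octyl]-4,5,6,7-tetrahydro-1-benzofuran-2-yl}ethyl]carbamate, via alkylzirconocene chloride 8 (not isolated), via trimethylsilyl enol ether 9 (not isolated)
Conditions: 4 (1.5 equiv), Cp2ZrHCl, CH2Cl2, rt; then 7, CuOTf·½C6H6 (10 mol %), (S,R,R)-BINOL/bis(1-phenylethyl)amine phosphoramidite (11 mol %), TMSCl, Et2O, 0 °C → rt; then MeOH, ZnCl2 (20 mol %), rt
Reagents that add atoms: none
Why: Proposed new method: asymmetric alkylative furan annulation, in which hydrozirconation gives the primary alkyl-Zr species, Zr→Cu transfer gives a ligated alkylcopper that π-binds the enone (LUMO lowered by the slim sp-alkynyl α-substituent) and delivers the chain to Cβ under ligand control to set C4 (S, future C5), TMSCl traps the regiodefined enolate, and ZnCl2/MeOH then drives 5-endo-dig O-closure on the alkyne with proto-demetalation to aromatise; the closest known reaction types are Cu/phosphoramidite conjugate addition of hydrozirconated alkenes to α-unsubstituted cycloalkenones, π-acid furan formation from 2-alkynyl enones with O- or arene nucleophiles, and ZnCl2 cycloisomerisation of alk-3-yn-1-ones.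

Step 4
Reactants: 10 tert-butyl N-[(1R)-1-{(4S)-4-[(5R)-5-(tert-butyldimethylsilyloxy)octyl]-4,5,6,7-tetrahydro-1-benzofuran-2-yl}ethyl]carbamate
Product: 12 tert-butyl (2R,5S)-5-[(5R)-5-(tert-butyldimethylsilyloxy)octyl]-2-methyl-3-oxo-3,5,6,7-tetrahydroquinoline-1(2H)-carboxylate, via 8a-hydroxy hemiaminal 11 (not isolated)
Conditions: mCPBA (1.05 equiv), CH2Cl2, 0 °C; then 2,6-lutidine, TFAA, 0 °C → rt
Reagents that add atoms: 3-chloroperoxybenzoic acid (mCPBA), OOC(=O)c1cccc(Cl)c1
Why: Aza-Achmatowicz oxidative ring expansion, in which peracid opens the electron-rich furan to the (Z)-ene-dione, the carbamate N–H closes on the former C7a ketone to give the six-membered hemiaminal (N1–C8a bond), and trifluoroacetylation followed by loss through the N-acyliminium ion can only eliminate toward C8 to give the enecarbamate, with C2 and C5 untouched.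

Step 5
Reactants: 12 tert-butyl (2R,5S)-5-[(5R)-5-(tert-butyldimethylsilyloxy)octyl]-2-methyl-3-oxo-3,5,6,7-tetrahydroquinoline-1(2H)-carboxylate
Product: 13 tert-butyl (2R,3R,5S)-5-[(5R)-5-(tert-butyldimethylsilyloxy)octyl]-3-hydroxy-2-methyl-3,5,6,7-tetrahydroquinoline-1(2H)-carboxylate
Conditions: NaBH4, CeCl3·7H2O, MeOH, −78 °C
Reagents that add atoms: none
Why: Luche 1,2-reduction, in which A(1,3) strain with the Boc group holds the C2 methyl pseudoaxial on the flat dienone ring, so hydride enters from the opposite face and gives the 2,3-cis (3R) alcohol.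

Step 6
Reactants: 13 tert-butyl (2R,3R,5S)-5-[(5R)-5-(tert-butyldimethylsilyloxy)octyl]-3-hydroxy-2-methyl-3,5,6,7-tetrahydroquinoline-1(2H)-carboxylate
Product: 14 tert-butyl (2R,3R,4aS,5S,8aR)-5-[(5R)-5-(tert-butyldimethylsilyloxy)octyl]-3-hydroxy-2-methyl-octahydroquinoline-1(2H)-carboxylate
Conditions: [Ir(cod)(PCy3)(py)]BArF (5 mol %), H2 (10 bar), CH2Cl2, rt
Reagents that add atoms: none
Why: Hydroxyl-directed hydrogenation with Crabtree's catalyst, in which Ir bound to the C3-OH delivers hydrogen to both C=C bonds of the s-trans diene on the OH face, which is also the face opposite the C5 chain, so H4a and H8a end up cis to each other, to H5 and to the C3 oxygen.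

Step 7
Reactants: 15 hexanal; 16 malonic acid
Product: 17 (E)-oct-2-enoic acid
Conditions: pyridine, piperidine (cat.), rt → 90 °C
Reagents that add atoms: none
Why: Doebner–Knoevenagel condensation with decarboxylation in pyridine gives the conjugated (E)-acid.

Step 8
Reactants: 14 tert-butyl (2R,3R,4aS,5S,8aR)-5-[(5R)-5-(tert-butyldimethylsilyloxy)octyl]-3-hydroxy-2-methyl-octahydroquinoline-1(2H)-carboxylate; 17 (E)-oct-2-enoic acid
Product: 18 tert-butyl (2R,3R,4aS,5S,8aR)-5-[(5R)-5-(tert-butyldimethylsilyloxy)octyl]-2-methyl-3-[(E)-oct-2-enoyloxy]-octahydroquinoline-1(2H)-carboxylate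
Conditions: DCC, DMAP, CH2Cl2, 0 °C → rt
Reagents that add atoms: none
Why: Steglich esterification of the only free hydroxyl proceeds with retention at C3 and without touching the E-alkene.

Step 9
Reactants: 18 tert-butyl (2R,3R,4aS,5S,8aR)-5-[(5R)-5-(tert-butyldimethylsilyloxy)octyl]-2-methyl-3-[(E)-oct-2-enoyloxy]-octahydroquinoline-1(2H)-carboxylate
Product: 19 (2R,3R,4aS,5S,8aR)-5-[(5R)-5-hydroxyoctyl]-2-methyl-decahydroquinolin-3-yl (E)-oct-2-enoate (target)
Conditions: TFA–H2O 9:1, 0 °C → rt; then aq. NaHCO3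
Reagents that add atoms: none
Why: Acidolysis removes Boc and the secondary TBS ether together, the enoate is acid-stable, and the mild basic work-up frees the amine and cleaves any transient trifluoroacetate.

## Compound list

1 | (R)-2-propyloxirane | CCC[C@@H]1CO1 | starting material
2 | allylmagnesium bromide | C=CC[Mg]Br | starting material
3 | bromomagnesium (R)-oct-7-en-4-olate | C=CCC[C@H](O[Mg]Br)CCC | intermediate
4 | (R)-tert-butyldimethyl(oct-7-en-4-yloxy)silane | C=CCC[C@H](O[Si](C)(C)C(C)(C)C)CCC | intermediate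
5 | 2-iodocyclohex-2-en-1-one | O=C1CCCC=C1I | starting material
6 | tert-butyl (R)-but-3-yn-2-ylcarbamate | C[C@@H](NC(=O)OC(C)(C)C)C#C | starting material
7 | tert-butyl N-[(2R)-4-(6-oxocyclohex-1-en-1-yl)but-3-yn-2-yl]carbamate | C[C@@H](NC(=O)OC(C)(C)C)C#CC1=CCCCC1=O | intermediate
8 | chloro[(5R)-5-(tert-butyldimethylsilyloxy)octyl]zirconocene | Cl[Zr](C1C=CC=C1)(C1C=CC=C1)CCCC[C@H](O[Si](C)(C)C(C)(C)C)CCC | intermediate
9 | tert-butyl N-[(2R)-4-{(6S)-6-[(5R)-5-(tert-butyldimethylsilyloxy)octyl]-2-(trimethylsilyloxy)cyclohex-1-en-1-yl}but-3-yn-2-yl]carbamate | C[C@@H](NC(=O)OC(C)(C)C)C#CC1=C(O[Si](C)(C)C)CCC[C@@H]1CCCC[C@H](O[Si](C)(C)C(C)(C)C)CCC | intermediate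
10 | tert-butyl N-[(1R)-1-{(4S)-4-[(5R)-5-(tert-butyldimethylsilyloxy)octyl]-4,5,6,7-tetrahydro-1-benzofuran-2-yl}ethyl]carbamate | C[C@@H](NC(=O)OC(C)(C)C)c1cc2c(o1)CCC[C@@H]2CCCC[C@H](O[Si](C)(C)C(C)(C)C)CCC | intermediate
11 | tert-butyl (2R,5S)-5-[(5R)-5-(tert-butyldimethylsilyloxy)octyl]-8a-hydroxy-2-methyl-3-oxo-3,5,6,7,8,8a-hexahydroquinoline-1(2H)-carboxylate (C8a epimers) | O=C1C=C2[C@@H](CCCC[C@H](O[Si](C)(C)C(C)(C)C)CCC)CCCC2(O)N(C(=O)OC(C)(C)C)[C@@H]1C | intermediate
12 | tert-butyl (2R,5S)-5-[(5R)-5-(tert-butyldimethylsilyloxy)octyl]-2-methyl-3-oxo-3,5,6,7-tetrahydroquinoline-1(2H)-carboxylate | O=C1C=C2[C@@H](CCCC[C@H](O[Si](C)(C)C(C)(C)C)CCC)CCC=C2N(C(=O)OC(C)(C)C)[C@@H]1C | intermediate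
13 | tert-butyl (2R,3R,5S)-5-[(5R)-5-(tert-butyldimethylsilyloxy)octyl]-3-hydroxy-2-methyl-3,5,6,7-tetrahydroquinoline-1(2H)-carboxylate | O[C@@H]1C=C2[C@@H](CCCC[C@H](O[Si](C)(C)C(C)(C)C)CCC)CCC=C2N(C(=O)OC(C)(C)C)[C@@H]1C | intermediate
14 | tert-butyl (2R,3R,4aS,5S,8aR)-5-[(5R)-5-(tert-butyldimethylsilyloxy)octyl]-3-hydroxy-2-methyl-octahydroquinoline-1(2H)-carboxylate | O[C@@H]1C[C@H]2[C@@H](CCCC[C@H](O[Si](C)(C)C(C)(C)C)CCC)CCC[C@H]2N(C(=O)OC(C)(C)C)[C@@H]1C | intermediate
15 | hexanal | CCCCCC=O | starting material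
16 | malonic acid | OC(=O)CC(=O)O | starting material
17 | (E)-oct-2-enoic acid | CCCCC/C=C/C(=O)O | intermediate
18 | tert-butyl (2R,3R,4aS,5S,8aR)-5-[(5R)-5-(tert-butyldimethylsilyloxy)octyl]-2-methyl-3-[(E)-oct-2-enoyloxy]-octahydroquinoline-1(2H)-carboxylate | CCCCC/C=C/C(=O)O[C@@H]1C[C@H]2[C@@H](CCCC[C@H](O[Si](C)(C)C(C)(C)C)CCC)CCC[C@H]2N(C(=O)OC(C)(C)C)[C@@H]1C | intermediate
19 | (2R,3R,4aS,5S,8aR)-5-[(5R)-5-hydroxyoctyl]-2-methyl-decahydroquinolin-3-yl (E)-oct-2-enoate | CCCCC/C=C/C(=O)O[C@@H]1C[C@H]2[C@@H](CCCC[C@H](O)CCC)CCC[C@H]2N[C@@H]1C | target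

## Step count and risks

Total step count: 9. Longest linear sequence: 7 (step 1 or 2, then 3, 4, 5, 6, 8, 9).

The three steps most likely to fail:

(a) Step 3, the new reaction. The α-alkynyl enone may react slowly or with low facial selectivity. The carbamate N–H may protonate some alkylzirconium. The ring closure may stall at the alkynyl ketone.

The fallback uses known chemistry only. It sets out from 4 and comes back at 10.
- Cyclohexane-1,3-dione is C-alkylated with commercial tert-butyl (R)-(4-chloro-3-oxobutan-2-yl)carbamate (K2CO3, DMF) to give the triketone tert-butyl N-[(2R)-4-(2,6-dioxocyclohexyl)-3-oxobutan-2-yl]carbamate F1.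
- Paal–Knorr cyclodehydration (PPTS, toluene, 80 °C) gives tert-butyl N-[(1R)-1-(4-oxo-4,5,6,7-tetrahydro-1-benzofuran-2-yl)ethyl]carbamate F2.
- KHMDS (2.2 equiv) and PhNTf2 give 2-[(1R)-1-(tert-butoxycarbonylamino)ethyl]-6,7-dihydro-1-benzofuran-4-yl trifluoromethanesulfonate F3.
- Alkene 4 is hydroborated with 9-BBN-H to give 9-[(5R)-5-(tert-butyldimethylsilyloxy)octyl]-9-borabicyclo[3.3.1]nonane F4.
- B-alkyl Suzuki–Miyaura coupling of the borane with the triflate (PdCl2(dppf), K3PO4, THF/DMF/H2O) gives tert-butyl N-[(1R)-1-{4-[(5R)-5-(tert-butyldimethylsilyloxy)octyl]-6,7-dihydro-1-benzofuran-2-yl}ethyl]carbamate F5.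
- Ir–PHOX asymmetric hydrogenation of this trisubstituted hetaryl alkene sets C4 (S) and gives 10.

(b) Step 4, the ring expansion and dehydration on a ring-fused, fully substituted furan terminus. The carbamate may close poorly on the hindered ketone. The ene-dione may isomerise to the E form. The dienone may be sensitive, and C2 lies α to the ketone.

The fallback sets out from 11, which is now worked up and used directly, and comes back at 14. C8a is set by ionic reduction instead of hydrogenation.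
- Et3SiH and BF3·OEt2 (CH2Cl2, −78 °C) reduce the N-acyliminium ion by axial hydride delivery, syn to the pseudoaxial C2 methyl (2,8a-trans). The product is tert-butyl (2R,5S,8aR)-5-[(5R)-5-(tert-butyldimethylsilyloxy)octyl]-2-methyl-3-oxo-3,5,6,7,8,8a-hexahydroquinoline-1(2H)-carboxylate F6.
- Luche reduction gives tert-butyl (2R,3R,5S,8aR)-5-[(5R)-5-(tert-butyldimethylsilyloxy)octyl]-3-hydroxy-2-methyl-3,5,6,7,8,8a-hexahydroquinoline-1(2H)-carboxylate F7.
- OH-directed hydrogenation of the single remaining alkene gives 14.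

(c) Step 6, the double directed hydrogenation. The reaction may stop at a tetrasubstituted C4a=C8a enecarbamate after 1,4-addition. The allylic alcohol may isomerise to the ketone. Selectivity may erode because the C2 methyl lies on the delivery face.

The fallback sets out from 12 and comes back at 14. It relies on steric control and reverses the order of the two reductions.
- H2 over Pd/C (EtOAc) saturates both C=C bonds from the face opposite the C5 chain. The product is tert-butyl (2R,4aS,5S,8aR)-5-[(5R)-5-(tert-butyldimethylsilyloxy)octyl]-2-methyl-3-oxo-octahydroquinoline-1(2H)-carboxylate F8.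
- L-Selectride (THF, −78 °C) attacks anti to the C2 methyl and gives 14.

## Further compounds

F1 | step 3 | tert-butyl N-[(2R)-4-(2,6-dioxocyclohexyl)-3-oxobutan-2-yl]carbamate | C[C@@H](NC(=O)OC(C)(C)C)C(=O)CC1C(=O)CCCC1=O
F2 | step 3 | tert-butyl N-[(1R)-1-(4-oxo-4,5,6,7-tetrahydro-1-benzofuran-2-yl)ethyl]carbamate | C[C@@H](NC(=O)OC(C)(C)C)c1cc2c(o1)CCCC2=O
F3 | step 3 | 2-[(1R)-1-(tert-butoxycarbonylamino)ethyl]-6,7-dihydro-1-benzofuran-4-yl trifluoromethanesulfonate | C[C@@H](NC(=O)OC(C)(C)C)c1cc2c(o1)CCC=C2OS(=O)(=O)C(F)(F)F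
F4 | step 3 | 9-[(5R)-5-(tert-butyldimethylsilyloxy)octyl]-9-borabicyclo[3.3.1]nonane | C1CC2CCCC(C1)B2CCCC[C@H](O[Si](C)(C)C(C)(C)C)CCC
F5 | step 3 | tert-butyl N-[(1R)-1-{4-[(5R)-5-(tert-butyldimethylsilyloxy)octyl]-6,7-dihydro-1-benzofuran-2-yl}ethyl]carbamate | C[C@@H](NC(=O)OC(C)(C)C)c1cc2c(o1)CCC=C2CCCC[C@H](O[Si](C)(C)C(C)(C)C)CCC
F6 | step 4 | tert-butyl (2R,5S,8aR)-5-[(5R)-5-(tert-butyldimethylsilyloxy)octyl]-2-methyl-3-oxo-3,5,6,7,8,8a-hexahydroquinoline-1(2H)-carboxylate | O=C1C=C2[C@@H](CCCC[C@H](O[Si](C)(C)C(C)(C)C)CCC)CCC[C@H]2N(C(=O)OC(C)(C)C)[C@@H]1C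
F7 | step 4 | tert-butyl (2R,3R,5S,8aR)-5-[(5R)-5-(tert-butyldimethylsilyloxy)octyl]-3-hydroxy-2-methyl-3,5,6,7,8,8a-hexahydroquinoline-1(2H)-carboxylate | O[C@@H]1C=C2[C@@H](CCCC[C@H](O[Si](C)(C)C(C)(C)C)CCC)CCC[C@H]2N(C(=O)OC(C)(C)C)[C@@H]1C
F8 | step 6 | tert-butyl (2R,4aS,5S,8aR)-5-[(5R)-5-(tert-butyldimethylsilyloxy)octyl]-2-methyl-3-oxo-octahydroquinoline-1(2H)-carboxylate | O=C1C[C@H]2[C@@H](CCCC[C@H](O[Si](C)(C)C(C)(C)C)CCC)CCC[C@H]2N(C(=O)OC(C)(C)C)[C@@H]1C
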